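What one asks of a small charge is what each dissolved portion is worth, and I asked the same of this flask, so I reckoned it in fractions of the solid substrate charged.

solid substrate 2.5 M; gas phase 97 mM (held); time 2.0 h

    starting material + dissolved gas → target (k1 = 0.00814 M⁻¹ s⁻¹)
    solid substrate ⇌ starting material, rate k2*(cs2 - [starting material]) while solid is left; crystals form when [starting material] > cs2 (cs2 = 1.3 M, k2 = 1.61 × 10⁻⁴ s⁻¹)
    dissolved gas → decomposed reagent (k3 = 1.27 × 10⁻⁴ s⁻¹)
    gas phase ⇌ dissolved gas, rate k4*(csat - [dissolved gas]) (k4 = 0.00963 s⁻¹, csat = 97 mM)
    starting material → side product (k5 = 0.00137 s⁻¹)

- target at 2.0 h, in percent of the solid substrate charged
- concentration of dissolved gas in solution at 2.0 h, in percent of saturation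

- given per volume of solution although it is solid: solid substrate
- at the start none of the gas is dissolved
- at the start none of the solid substrate is in solution
- run time (flask): 2.0 h

The bench rule says that a stirred suspension keeps its solution saturated, which here would have put starting material at 52.0% of the charge. That rule needs dissolving to outrun removal, so I held the dissolving coefficient against the two coefficients that remove starting material, with the gas taken at saturation. The ratio came to 0.0746, far below one, and the rule failed. I froze instead the level at which dissolving balances removal, a quasi-steady state:

starting material = solubility share × dissolving / (dissolving + side path + target path) = 3.61% of the charge

With starting material frozen there, I froze the dissolved gas as well: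

dissolved gas = transfer / (transfer + decomposition + uptake by starting material) = 91.8% of saturation

The two frozen levels gave the quantity I carried:

target path / (target path + side path) = 34.6%

This is the selectivity, the share of consumed starting material that ends as target. By 2.0 h, dissolving at the frozen rate had delivered 56.1% of the charge, less than the whole charge, so solid remained and the target came from what had passed through solution:

target = selectivity × (dissolved − still in solution) = 18.2% of the charge

The forecast gave 18.2% (from 17% to 19.5%) and 91.6% (from 90.5% to 92.5%), with “most of it lost to the side product rather than converted to target”. The simulated flask gave 18.1% and 91.6%.

The side path and the time given acted together to hold this flask at that yield: without the path from starting material to side product it reached 40.0%, and left until 20.0 h it reached 34.6%, the selectivity of 34.6% again, with solid substrate at 0%.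

In the neighbour flask charged with 1.0 M of solid substrate, the frozen dissolving rate needed 1.43 h, less than the 2.0 h allowed, so I took the whole charge through and expected 34.6% as target. That neighbour flask gave 34.6%.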